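**Retrosynthetic overview**

1. Longipinane numbering is used: C1 ketone, C2=C3 (methyl on C3), bridgeheads C4 and C11, one-carbon bridges C5 and C10 (C10 quaternary, methyl), C6 gem-dimethyl, carbinols C7–C9. The endgame is C9 angeloylation, desilylation and C8 isovalerylation of a 7,8,9-trioxygenated longipin-2-en-1-one.
2. Key disconnection: the C9–C10 bond of the seven-membered ring, made from a C9 aldehyde and an exocyclic C10=CH2 group by a hydrogen-atom-transfer-initiated cobalt/chromium reductive alkene–aldehyde cyclisation. The same event creates the C10 methyl group, the quaternary centre and the C9 carbinol.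
3. Enabling feature: the methylidene group sits on the one-carbon (cyclobutane) bridge C10 of a bicyclo[3.1.1]heptenone, between the bridgeheads C4 and C11, so it cannot migrate into the ring (Bredt). It is syn to the side chain on the other one-carbon bridge C5 (C6–C9), so Markovnikov H-atom transfer puts a tertiary radical within reach of the C9 aldehyde.
4. The bicyclic enone comes from an intramolecular Horner–Wadsworth–Emmons closure of the six-membered ring (C2=C3) across the cis-1,3 positions of a methylidenecyclobutane. That ring comes from a 3-substituted cyclobutanone (dichloroketene [2+2]), desymmetrised by a chiral lithium amide and elaborated at both α-carbons.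
5. The side chain with C7 and C8 comes from (R)-glyceraldehyde acetonide and prenyl bromide. Ring order: cyclobutane, then six-membered enone ring, then seven-membered ring.

Key step: step 16

Remark on shorthand: "chain A" is C(CH3)2–CH(OTBS)–[(4R)-2,2-dimethyl-1,3-dioxolan-4-yl] with the silyloxy carbon (S), as in 3; "future C…" refers to longipinane numbering.
Assumption: the (R,R) antipode of the lithium amide in step 5 is taken as the one that deprotonates the methylene that becomes C11; if the sense is opposite, the (S,S) amide is used with no other change.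

**Step 1**
Reactants: 1 (R)-2,2-dimethyl-1,3-dioxolane-4-carbaldehyde [(R)-glyceraldehyde acetonide]
Product: 2 (1S)-1-[(4R)-2,2-dimethyl-1,3-dioxolan-4-yl]-2,2-dimethylbut-3-en-1-ol
Conditions: prenyl bromide, Zn dust, THF/sat. aq. NH4Cl, 0 → 23 °C
Reagents that add atoms: prenyl bromide, CC(C)=CCBr
Why: Barbier-type zinc allylation reacts at the γ-carbon of the prenyl unit, installing the gem-dimethyl carbon (future C6) and the vinyl group, and non-chelated Felkin–Anh addition anti to the dioxolane C–O bond should give mainly the 1,2-anti (1S) carbinol (future C7), the minor epimer being removed by chromatography.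

**Step 2**
Reactants: 2 (1S)-1-[(4R)-2,2-dimethyl-1,3-dioxolan-4-yl]-2,2-dimethylbut-3-en-1-ol
Product: 3 tert-butyldimethylsilyl ether of 2
Conditions: TBSOTf, 2,6-lutidine, CH2Cl2, 0 °C
Reagents that add atoms: tert-butyldimethylsilyl triflate, CC(C)(C)[Si](C)(C)OS(=O)(=O)C(F)(F)F
Why: silylation of the hindered neopentyl-type secondary alcohol with the reactive silyl triflate, no stereocentre being touched.

**Step 3**
Reactants: 3 tert-butyldimethylsilyl ether of 2
Product: 4 2,2-dichloro-3-(chain A)cyclobutan-1-one (both configurations at ring C3)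
Conditions: Cl3CCOCl, Zn dust, DME/Et2O, ultrasound, 20 °C
Reagents that add atoms: trichloroacetyl chloride, ClC(=O)C(Cl)(Cl)Cl
Why: ketene–alkene [2+2] cycloaddition in which dichloroketene, formed in situ, adds to the terminal alkene with its carbonyl carbon on the CH2 terminus and so builds the cyclobutane; the new ring stereocentre is lost again in step 4.

**Step 4**
Reactants: 4 2,2-dichloro-3-(chain A)cyclobutan-1-one
Product: 5 3-(chain A)cyclobutan-1-one
Conditions: Zn dust, AcOH, 23 °C
Reagents that add atoms: none
Why: reductive dechlorination of the α,α-dichloroketone through zinc enolates gives the symmetric cyclobutanone whose two α-methylene groups are the future C4 and C11.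

**Step 5**
Reactants: 5 3-(chain A)cyclobutan-1-one
Product: 6 trimethyl{[3-(chain A)cyclobut-1-en-1-yl]oxy}silane, single ring epimer (enol carbon = future C11)
Conditions: lithium (R,R)-bis(1-phenylethyl)amide (preformed), TMSCl, THF, −100 °C
Reagents that add atoms: chlorotrimethylsilane, C[Si](C)(C)Cl
Why: desymmetrising deprotonation of a 3-substituted cyclobutanone by a C2-symmetric chiral lithium amide with internal silyl quench; the reagent selects one α-methylene, which makes the ring carbon bearing chain A a defined stereocentre (future C5), the remote chain stereocentres being expected to have little influence.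

**Step 6**
Reactants: 6 trimethyl{[3-(chain A)cyclobut-1-en-1-yl]oxy}silane
Product: 7 trans-2-(dimethoxymethyl)-3-(chain A)cyclobutan-1-one
Conditions: HC(OMe)3, TMSOTf (cat.), CH2Cl2, −78 °C
Reagents that add atoms: trimethyl orthoformate, COC(OC)OC
Why: Mukaiyama-type addition of the silyl enol ether to the dimethoxycarbenium ion; the electrophile enters anti to the neighbouring chain A, so the masked formyl group (future C1) is trans to it, which is also the thermodynamic arrangement.

**Step 7**
Reactants: 7 trans-2-(dimethoxymethyl)-3-(chain A)cyclobutan-1-one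
Product: 9 2-(dimethoxymethyl)-3-(chain A)-4-[1-(triethylsilyloxy)ethyl]cyclobutan-1-one (2,3-trans/3,4-trans; both carbinol epimers), via lithium aldolate 8 (not isolated)
Conditions: LDA, THF, −78 °C; CH3CHO; TESCl, −78 → 0 °C
Reagents that add atoms: acetaldehyde, CC=O; chlorotriethylsilane, CC[Si](Cl)(CC)CC
Why: kinetic deprotonation at the unsubstituted α'-methylene and aldol addition anti to chain A place the two-carbon unit (future C3 and its methyl) cis to the acetal and trans to the chain; the carbinol configuration is irrelevant because it is oxidised in step 11.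

**Step 8**
Reactants: 9 2-(dimethoxymethyl)-3-(chain A)-4-[1-(triethylsilyloxy)ethyl]cyclobutan-1-one
Product: 10 1-(dimethoxymethyl)-2-methylidene-4-(chain A)-3-[1-(triethylsilyloxy)ethyl]cyclobutane (relative configuration as in 9)
Conditions: Cp2TiMe2, toluene, 65 °C, dark
Reagents that add atoms: dimethyltitanocene, C[Ti](C)(C1C=CC=C1)C1C=CC=C1
Why: Petasis olefination; the non-basic titanium methylidene converts the strained, enolisable cyclobutanone into the exocyclic alkene (future C10=CH2) without epimerising the two α-stereocentres or eliminating the β-oxygen groups.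

**Step 9**
Reactants: 10 1-(dimethoxymethyl)-2-methylidene-4-(chain A)-3-[1-(triethylsilyloxy)ethyl]cyclobutane
Product: 11 3-(1-hydroxyethyl)-2-methylidene-4-(chain A)cyclobutane-1-carbaldehyde (formyl and hydroxyethyl cis, both trans to chain A)
Conditions: PPTS, acetone/H2O, 40 °C
Reagents that add atoms: water, O
Why: mild acid hydrolysis cleaves the dimethyl acetal and the triethylsilyl ether, while the dioxolane is maintained by the acetone solvent and the hindered TBS ether is stable.

**Step 10**
Reactants: 11 3-(1-hydroxyethyl)-2-methylidene-4-(chain A)cyclobutane-1-carbaldehyde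
Product: 12 dimethyl {2-[3-(1-hydroxyethyl)-2-methylidene-4-(chain A)cyclobutyl]-2-oxoethyl}phosphonate
Conditions: (MeO)2P(O)CHN2, SnCl2 (cat.), CH2Cl2, 23 °C
Reagents that add atoms: dimethyl (diazomethyl)phosphonate, COP(=O)(OC)C=[N+]=[N-]
Why: Roskamp homologation, in which Lewis-acid-promoted addition of the diazophosphonate to the aldehyde, 1,2-hydride shift and loss of N2 give the β-ketophosphonate (future C1 and C2) without base, so the allylic α-stereocentre is not enolised.

**Step 11**
Reactants: 12 dimethyl {2-[3-(1-hydroxyethyl)-2-methylidene-4-(chain A)cyclobutyl]-2-oxoethyl}phosphonate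
Product: 13 dimethyl {2-[3-acetyl-2-methylidene-4-(chain A)cyclobutyl]-2-oxoethyl}phosphonate
Conditions: Dess–Martin periodinane, NaHCO3, CH2Cl2, 0 → 23 °C
Reagents that add atoms: none
Why: buffered Dess–Martin oxidation of the secondary alcohol to the methyl ketone (future C3) under neutral conditions that should not move the exocyclic double bond.

**Step 12**
Reactants: 13 dimethyl {2-[3-acetyl-2-methylidene-4-(chain A)cyclobutyl]-2-oxoethyl}phosphonate
Product: 14 4-methyl-6-methylidene-7-(chain A)bicyclo[3.1.1]hept-3-en-2-one (chain A on C7 syn to the methylidene bridge C6)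
Conditions: LiCl, i-Pr2NEt, MeCN, 23 → 40 °C, high dilution
Reagents that add atoms: none
Why: intramolecular Horner–Wadsworth–Emmons reaction under Masamune–Roush conditions; the weak amine deprotonates only the lithium-chelated phosphonate, the cis-1,3 acyl groups close the six-membered ring, irreversible loss of phosphate pays for the strain of the bicyclo[3.1.1]heptene, and no new stereocentre is formed.

**Step 13**
Reactants: 14 4-methyl-6-methylidene-7-(chain A)bicyclo[3.1.1]hept-3-en-2-one
Product: 15 4-methyl-6-methylidene-7-[C(CH3)2–CH(OTBS)–CH(OH)–CH2OH]bicyclo[3.1.1]hept-3-en-2-one (stereocentres as in 14)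
Conditions: AcOH/H2O/THF, 40 °C
Reagents that add atoms: none
Why: acid hydrolysis of the terminal acetonide, which should leave the hindered TBS ether, the enone and the Bredt-protected methylidene group untouched.

**Step 14**
Reactants: 15 diol from 14
Product: 16 bis(triethylsilyl) ether of 15
Conditions: TESOTf, 2,6-lutidine, CH2Cl2, −78 °C
Reagents that add atoms: triethylsilyl triflate, CC[Si](CC)(CC)OS(=O)(=O)C(F)(F)F
Why: silylation of both hydroxyls at low temperature, which places a non-chelating silyl ether on the future C8 oxygen.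

**Step 15**
Reactants: 16 bis(triethylsilyl) ether of 15
Product: 17 4-methyl-6-methylidene-7-[C(CH3)2–CH(OTBS)–CH(OTES)–CHO]bicyclo[3.1.1]hept-3-en-2-one (stereocentres as in 14)
Conditions: (COCl)2, DMSO, CH2Cl2, −78 → −30 °C; Et3N
Reagents that add atoms: none
Why: Swern oxidation, under which a primary triethylsilyl ether is cleaved and oxidised directly to the aldehyde while secondary TES and TBS ethers survive; the α-silyloxy aldehyde is used at once.

**Step 16 (key step)**
Reactants: 17 aldehyde with the exocyclic methylidene group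
Product: 19 7-(tert-butyldimethylsilyloxy)-9-hydroxy-8-(triethylsilyloxy)longipin-2-en-1-one (stereocentres as in 22), via tertiary cyclobutyl radical 18 (not isolated)
Conditions: Co(salen) complex C36H52CoN2O2 (10 mol %), CrCl3 (30 mol %), PhSiH3, THF (0.005 M), 23 °C; aq. NaHCO3 work-up
Reagents that add atoms: none
Why: A cobalt hydride (trivalent cobalt, from the salen complex and PhSiH3) transfers a hydrogen atom to the CH2 terminus of the electron-neutral exocyclic alkene (Markovnikov MHAT), which creates the C10 methyl group and the tertiary cyclobutyl radical 18; this is captured by divalent chromium to give a nucleophilic tertiary alkylchromium species that adds to the C9 aldehyde. The closest known reaction type is the cobalt/chromium-cocatalysed branch-selective reductive coupling of 1,1-disubstituted alkenes with aldehydes, run here intramolecularly. The seven-membered ring closes in an exo mode onto the C=O (7-exo-trig in the radical description, a Nozaki–Hiyama–Kishi-type carbonyl addition in the polar one) and completes the bicyclo[4.1.1]octane part of the tricycle. The quaternary centre C10 is controlled by the tether: only the face of C10 syn to the C5 side chain can reach C9, so the new methyl must lie over the enone bridge. The C9 carbinol is controlled by the C8 silyl ether: C10 must attack the carbonyl face gauche to C7, and the non-chelating OTES group should orient the C=O dipole anti to the C8–O bond (Cornforth arrangement), which leads to the 8,9-trans carbinol. The step needs chemoselectivity for the alkene over the enone and for the aldehyde over the ketone: hydrogen-atom transfer prefers the electron-rich 1,1-disubstituted alkene, alkylchromium reagents add to aldehydes much faster than to ketones, and Bredt's rule excludes isomerisation of the methylidene group.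

**Step 17**
Reactants: 19 7-(tert-butyldimethylsilyloxy)-9-hydroxy-8-(triethylsilyloxy)longipin-2-en-1-one
Product: 20 9-angeloyloxy-7-(tert-butyldimethylsilyloxy)-8-(triethylsilyloxy)longipin-2-en-1-one (stereocentres as in 22)
Conditions: angelic acid, 2,4,6-trichlorobenzoyl chloride, Et3N, toluene, 23 °C; then 19, 80 °C
Reagents that add atoms: angelic acid [(Z)-2-methylbut-2-enoic acid], C/C=C(/C)C(=O)O
Why: Yamaguchi-type mixed-anhydride esterification, suited to hindered secondary alcohols and run without a nucleophilic catalyst so that the (Z)-angelate should not isomerise to the tiglate.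

**Step 18**
Reactants: 20 9-angeloyloxy-7-(tert-butyldimethylsilyloxy)-8-(triethylsilyloxy)longipin-2-en-1-one
Product: 21 9-angeloyloxy-7,8-dihydroxylongipin-2-en-1-one (stereocentres as in 22)
Conditions: HF·pyridine, pyridine/THF, 0 → 23 °C
Reagents that add atoms: none
Why: acidic fluoride desilylation removes both silyl ethers under conditions that should not cause acyl migration or ester cleavage.

**Step 19**
Reactants: 21 9-angeloyloxy-7,8-dihydroxylongipin-2-en-1-one
Product: 22 (4R,5S,7S,8S,9S,10R,11R)-9-angeloyloxy-7-hydroxy-8-(3-methylbutanoyloxy)longipin-2-en-1-one (CNP0251293.1)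
Conditions: isovaleric anhydride, pyridine, DMAP (cat.), CH2Cl2, −20 → 0 °C
Reagents that add atoms: isovaleric anhydride (3-methylbutanoic anhydride), CC(C)CC(=O)OC(=O)CC(C)C
Why: site-selective acylation, since the C8 hydroxyl is an ordinary secondary alcohol whereas the C7 hydroxyl is neopentyl-like next to the gem-dimethyl carbon C6 and should stay free.

**Compound list**

1 | (R)-2,2-dimethyl-1,3-dioxolane-4-carbaldehyde | O=C[C@H]1COC(C)(C)O1 | starting material
2 | (1S)-1-[(4R)-2,2-dimethyl-1,3-dioxolan-4-yl]-2,2-dimethylbut-3-en-1-ol | C=CC(C)(C)[C@H](O)[C@H]1COC(C)(C)O1 | intermediate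
3 | TBS ether of 2 | C=CC(C)(C)[C@H](O[Si](C)(C)C(C)(C)C)[C@H]1COC(C)(C)O1 | intermediate
4 | 2,2-dichloro-3-(chain A)cyclobutan-1-one (ring epimers) | O=C1CC(C(C)(C)[C@H](O[Si](C)(C)C(C)(C)C)[C@H]2COC(C)(C)O2)C1(Cl)Cl | intermediate
5 | 3-(chain A)cyclobutan-1-one | O=C1CC(C1)C(C)(C)[C@H](O[Si](C)(C)C(C)(C)C)[C@H]2COC(C)(C)O2 | intermediate
6 | trimethyl{[3-(chain A)cyclobut-1-en-1-yl]oxy}silane, single ring epimer | C[Si](C)(C)OC1=C[C@H](C1)C(C)(C)[C@H](O[Si](C)(C)C(C)(C)C)[C@H]2COC(C)(C)O2 | intermediate
7 | trans-2-(dimethoxymethyl)-3-(chain A)cyclobutan-1-one | COC(OC)[C@H]1C(=O)C[C@@H]1C(C)(C)[C@H](O[Si](C)(C)C(C)(C)C)[C@H]2COC(C)(C)O2 | intermediate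
8 | lithium aldolate of 7 with acetaldehyde (not isolated) | COC(OC)[C@H]1C(=O)[C@@H](C(C)[O-])[C@@H]1C(C)(C)[C@H](O[Si](C)(C)C(C)(C)C)[C@H]2COC(C)(C)O2.[Li+] | intermediate
9 | 2-(dimethoxymethyl)-3-(chain A)-4-[1-(triethylsilyloxy)ethyl]cyclobutan-1-one | COC(OC)[C@H]1C(=O)[C@@H](C(C)O[Si](CC)(CC)CC)[C@@H]1C(C)(C)[C@H](O[Si](C)(C)C(C)(C)C)[C@H]2COC(C)(C)O2 | intermediate
10 | 1-(dimethoxymethyl)-2-methylidene-4-(chain A)-3-[1-(triethylsilyloxy)ethyl]cyclobutane | COC(OC)[C@H]1C(=C)[C@@H](C(C)O[Si](CC)(CC)CC)[C@@H]1C(C)(C)[C@H](O[Si](C)(C)C(C)(C)C)[C@H]2COC(C)(C)O2 | intermediate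
11 | 3-(1-hydroxyethyl)-2-methylidene-4-(chain A)cyclobutane-1-carbaldehyde | O=C[C@H]1C(=C)[C@@H](C(C)O)[C@@H]1C(C)(C)[C@H](O[Si](C)(C)C(C)(C)C)[C@H]2COC(C)(C)O2 | intermediate
12 | dimethyl {2-[3-(1-hydroxyethyl)-2-methylidene-4-(chain A)cyclobutyl]-2-oxoethyl}phosphonate | COP(=O)(OC)CC(=O)[C@H]1C(=C)[C@@H](C(C)O)[C@@H]1C(C)(C)[C@H](O[Si](C)(C)C(C)(C)C)[C@H]2COC(C)(C)O2 | intermediate
13 | dimethyl {2-[3-acetyl-2-methylidene-4-(chain A)cyclobutyl]-2-oxoethyl}phosphonate | COP(=O)(OC)CC(=O)[C@H]1C(=C)[C@@H](C(C)=O)[C@@H]1C(C)(C)[C@H](O[Si](C)(C)C(C)(C)C)[C@H]2COC(C)(C)O2 | intermediate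
14 | 4-methyl-6-methylidene-7-(chain A)bicyclo[3.1.1]hept-3-en-2-one | CC1(C)OC[C@@H](O1)[C@@H](O[Si](C)(C)C(C)(C)C)C(C)(C)[C@@H]2[C@H]3C(=O)C=C(C)[C@@H]2C3=C | intermediate
15 | diol from 14 | OC[C@@H](O)[C@@H](O[Si](C)(C)C(C)(C)C)C(C)(C)[C@@H]2[C@H]3C(=O)C=C(C)[C@@H]2C3=C | intermediate
16 | bis(triethylsilyl) ether of 15 | CC[Si](CC)(CC)OC[C@@H](O[Si](CC)(CC)CC)[C@@H](O[Si](C)(C)C(C)(C)C)C(C)(C)[C@@H]2[C@H]3C(=O)C=C(C)[C@@H]2C3=C | intermediate
17 | aldehyde with exocyclic methylidene (cyclisation precursor) | O=C[C@@H](O[Si](CC)(CC)CC)[C@@H](O[Si](C)(C)C(C)(C)C)C(C)(C)[C@@H]2[C@H]3C(=O)C=C(C)[C@@H]2C3=C | intermediate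
18 | tertiary cyclobutyl radical at future C10 (not isolated) | O=C[C@@H](O[Si](CC)(CC)CC)[C@@H](O[Si](C)(C)C(C)(C)C)C(C)(C)[C@@H]2[C@H]3C(=O)C=C(C)[C@@H]2[C]3C | intermediate
19 | 7-(tert-butyldimethylsilyloxy)-9-hydroxy-8-(triethylsilyloxy)longipin-2-en-1-one | O[C@@H]1[C@@H](O[Si](CC)(CC)CC)[C@@H](O[Si](C)(C)C(C)(C)C)C(C)(C)[C@@H]2[C@H]3C(=O)C=C(C)[C@@H]2[C@@]13C | intermediate
20 | 9-angeloyloxy-7-(tert-butyldimethylsilyloxy)-8-(triethylsilyloxy)longipin-2-en-1-one | C/C=C(/C)C(=O)O[C@@H]1[C@@H](O[Si](CC)(CC)CC)[C@@H](O[Si](C)(C)C(C)(C)C)C(C)(C)[C@@H]2[C@H]3C(=O)C=C(C)[C@@H]2[C@@]13C | intermediate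
21 | 9-angeloyloxy-7,8-dihydroxylongipin-2-en-1-one | C/C=C(/C)C(=O)O[C@@H]1[C@@H](O)[C@@H](O)C(C)(C)[C@@H]2[C@H]3C(=O)C=C(C)[C@@H]2[C@@]13C | intermediate
22 | (4R,5S,7S,8S,9S,10R,11R)-9-angeloyloxy-7-hydroxy-8-(3-methylbutanoyloxy)longipin-2-en-1-one | C/C=C(/C)C(=O)O[C@@H]1[C@@H](OC(=O)CC(C)C)[C@@H](O)C(C)(C)[C@@H]2[C@H]3C(=O)C=C(C)[C@@H]2[C@@]13C | target

**Step count and risks**

Total step count: 19. Longest linear sequence: 19 steps (1 → 22).

Steps most likely to fail:

1. Step 16 (key step). The tertiary radical may be reduced before it is captured and closes the ring, and the two faces of the aldehyde may be discriminated poorly, giving the C9 epimer. Fallback, from 17 back to 19: the ring is closed in the free-radical manifold (Fe(acac)3, PhSiH3, EtOH/ethylene glycol, 60 °C; radical addition to the aldehyde and reduction of the alkoxyl radical) without regard to C9, which gives 19 together with its C9 epimer F1. The mixture is oxidised with Dess–Martin periodinane to the C9 ketone F2. The secondary TES ether is removed selectively (PPTS, MeOH, 0 °C) to give the α-hydroxy ketone F3. Hydroxyl-directed reduction with Me4NBH(OAc)3 (AcOH/MeCN, −20 °C), with hydride delivered from the face of the C8 hydroxyl, should give the 8,9-trans diol F4. Selective silylation of the less hindered C8 hydroxyl (TESCl, imidazole, DMF, −20 °C) returns to 19.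

2. Step 5. The chiral amide may differentiate the two α-methylene groups poorly, so that the core is formed in both senses relative to the side chain. Fallback, from 5 back to 7: asymmetric induction is given up in favour of a separation of diastereomers. Ketone 5 is deprotonated with LDA in the presence of TMSCl to give 6 together with its ring epimer F5. The mixture is taken through the orthoformate alkylation of step 6, and 7 is separated from its diastereomer F6 by chromatography (or, failing that, later at the rigid bicyclic enone stage).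

3. Step 12. Olefination of the methyl ketone may be slow, leaving time for the exocyclic double bond to migrate into conjugation or for epimerisation of the allylic α-centres. Fallback, from 11 back to 14, bypassing steps 10–12: the ring is closed by a directional aldol condensation and the methyl group is added afterwards. Oxidation of 11 with Dess–Martin periodinane gives the keto aldehyde F7. Aldol condensation of the methyl ketone onto the aldehyde (piperidinium acetate, benzene, 60 °C) gives the methyl-free, regio-transposed bicyclic enone F8. 1,2-Addition of MeLi (CeCl3, THF, −78 °C) gives the tertiary allylic alcohol F9. Oxidative 1,3-transposition with pyridinium chlorochromate (C5H5NH)(CrO3Cl) in CH2Cl2 then gives 14.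

**Further compounds**

F1 | step 16 | C9 epimer of 19 | O[C@H]1[C@@H](O[Si](CC)(CC)CC)[C@@H](O[Si](C)(C)C(C)(C)C)C(C)(C)[C@@H]2[C@H]3C(=O)C=C(C)[C@@H]2[C@@]13C
F2 | step 16 | 7-(tert-butyldimethylsilyloxy)-8-(triethylsilyloxy)longipin-2-ene-1,9-dione | O=C1[C@@H](O[Si](CC)(CC)CC)[C@@H](O[Si](C)(C)C(C)(C)C)C(C)(C)[C@@H]2[C@H]3C(=O)C=C(C)[C@@H]2[C@@]13C
F3 | step 16 | 7-(tert-butyldimethylsilyloxy)-8-hydroxylongipin-2-ene-1,9-dione | O=C1[C@@H](O)[C@@H](O[Si](C)(C)C(C)(C)C)C(C)(C)[C@@H]2[C@H]3C(=O)C=C(C)[C@@H]2[C@@]13C
F4 | step 16 | 7-(tert-butyldimethylsilyloxy)-8,9-dihydroxylongipin-2-en-1-one (8,9-trans) | O[C@@H]1[C@@H](O)[C@@H](O[Si](C)(C)C(C)(C)C)C(C)(C)[C@@H]2[C@H]3C(=O)C=C(C)[C@@H]2[C@@]13C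
F5 | step 5 | ring epimer of 6 | C[Si](C)(C)OC1=C[C@@H](C1)C(C)(C)[C@H](O[Si](C)(C)C(C)(C)C)[C@H]2COC(C)(C)O2
F6 | step 5 | diastereomer of 7 with both ring centres inverted | COC(OC)[C@@H]1C(=O)C[C@H]1C(C)(C)[C@H](O[Si](C)(C)C(C)(C)C)[C@H]2COC(C)(C)O2
F7 | step 12 | 3-acetyl-2-methylidene-4-(chain A)cyclobutane-1-carbaldehyde | O=C[C@H]1C(=C)[C@@H](C(C)=O)[C@@H]1C(C)(C)[C@H](O[Si](C)(C)C(C)(C)C)[C@H]2COC(C)(C)O2
F8 | step 12 | 6-methylidene-7-(chain A)bicyclo[3.1.1]hept-3-en-2-one with the carbonyl on future C3 | CC1(C)OC[C@@H](O1)[C@@H](O[Si](C)(C)C(C)(C)C)C(C)(C)[C@@H]2[C@H]3C=CC(=O)[C@@H]2C3=C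
F9 | step 12 | 2-methyl-6-methylidene-7-(chain A)bicyclo[3.1.1]hept-3-en-2-ol | CC1(C)OC[C@@H](O1)[C@@H](O[Si](C)(C)C(C)(C)C)C(C)(C)[C@@H]2[C@H]3C=CC(C)(O)[C@@H]2C3=C
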